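The readings are simulated for substances that don't exist, noise included.

The ochre run starts so slowly that it reads 0.0048 M at 0.89 h, and two chemists dispute what kind of clock that slow start, the induction period, shows.

| flask | substrate | free catalyst | time |
|---|---|---|---|
| ochre | 0.250 M | 0.0250 M |  |
| grey | 0.120 M | 0.0250 M |  |
| teal | 0.250 M | 0.00630 M | 5.6 h |

| run | time / h | [product] / M |
|---|---|---|
| ochre run | 0.22 | 0 |
| ochre run | 0.35 | 0.0010 |
| ochre run | 0.56 | 0.0013 |
| ochre run | 0.89 | 0.0048 |
| ochre run | 1.4 | 0.0087 |
| ochre run | 2.2 | 0.0201 |
| ochre run | 3.5 | 0.0439 |
| ochre run | 5.6 | 0.0946 |
| grey run | 0.22 | 0.0010 |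
| grey run | 0.35 | 7 × 10⁻⁴ |
| grey run | 0.56 | 0.0027 |
| grey run | 0.89 | 0.0025 |
| grey run | 1.4 | 0.0033 |
| grey run | 2.2 | 0.0074 |
| grey run | 3.5 | 0.0168 |
| grey run | 5.6 | 0.0328 |

(scatter of a reading: 0.001 M)

- how the opening rate goes with [substrate] round the charge of the ochre run: the exponent of the rate at two percent of substrate gone to product (one fixed amount of product, the same in the runs compared)
- product in the teal run at 5.6 h, as a share of the substrate charged

- Overall: substrate -> product, with free catalyst as catalyst.
- Constant volume, constant temperature.
- An order is taken over about fifteen percent of the charge, up and down.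

Late in the ochre run, product goes from 0.0439 M at 3.5 h to 0.0946 M at 5.6 h. From this stretch both take the doubling time, the hours product needs to double late in a run, which comes to 1.90 h. The same reckoning on the grey run gives 2.18 h, a little longer, although its last reading is a third of the ochre one.

The first chemist says that the catalyst charge sets the speed of the clock. The teal run has a quarter of the ochre catalyst, so its 5.6 h match the ochre run at 1.41 h, whose reading is 3.48% of the charge. Its doubling time would stretch to 7.52 h. This view is exact for a flask in which every step goes in proportion to the catalyst.

The second chemist, and I with her, makes a different guess, for the ochre and grey runs carry the same catalyst charge and show nothing of how the catalyst acts: the guess keeps the clock and scales the height by the catalyst ratio. The teal run then makes the ochre product times that ratio, 9.54% of its charge, which is 1.99 doublings below the ochre run.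

The forecast, 0.9 and 4.2%, takes the first side, with the words “Time then scales with catalyst”.

The simulation gives an order of 0.73 and 17.2%, above both reckonings, from these steps:

    2 active catalyst ⇌ catalyst dimer, settled at all times (84.80 L mol⁻¹)
    active catalyst + substrate → product + active catalyst (6.120 L mol⁻¹ h⁻¹)
    free catalyst → active catalyst (0.4608 h⁻¹)
    substrate + product → 2 product (1.170 L mol⁻¹ h⁻¹)

At the amount of product that is two percent of the ochre charge, the grey run's rate is 0.58 of the ochre rate. The teal run ends 1.14 doublings below the ochre run at 5.6 h, which is 2.17 h of ochre time. In the grey run, one grey doubling time counted from its quarter mark at 5.16 h lands at 7.34 h, while its half mark stands at 8.86 h.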